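**Retrosynthetic overview**

1. The target comes from its tert-butyl ester by acidolysis; the side-chain carbinol comes from a Felkin reduction of the ketone next to the pyranone, and the ring C–H next to it from a decarboxylative protonation.
2. Key step: one pot joins a butenolide acrylate with a β-ketoester that carries a γ-hydroxybutenolide (a masked formylacrylate). A Michael/Michael/lactolisation cascade, modelled on the presumed biogenesis, forms the cyclopentane, both quaternary carbons and the spiro-lactol.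
3. The β-ketoester partner comes from a pyranone β-ketoester and an allylic bromide (C-alkylation, then acid unmasking of the pseudoacid).
4. The pyranone β-ketoester comes from a glyoxylate hetero-Diels–Alder adduct; the butenolide acrylate from an ynoate by hydrostannation, lactonisation and Stille coupling.
5. Ring order: butenolide and dihydropyranone separately, then the hydroxybutenolide, then cyclopentane and spiro-lactol together in the key step.

Assumption: the biogenesis is taken to be a double conjugate addition (an activated polyketide methylene adds to an alkylitaconate-derived butenolide acrylate, and the ester enolate so formed adds to a ring-opened γ-hydroxybutenolide), followed by lactol closure and loss of CO2.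

Assumption: tert-butyl 2-bromoacrylate, (1E)-1-methoxybuta-1,3-diene, ethyl glyoxylate and 2,2-dimethoxyacetaldehyde are bought, and the lactol carbon of the target is its thermodynamic epimer.

**Route**

Step 1
Reactants: 1 heptanal; 2 methyl propiolate
Product: 3 methyl (4S)-4-hydroxydec-2-ynoate
Conditions: Me2Zn (3 equiv), (R,R)-ProPhenol (20 mol%; ligand antipode chosen for 4S), Ph3PO (40 mol%), PhMe, 4 °C
Reagents that add atoms: none
Why: Zinc–ProPhenol-catalysed asymmetric alkynylation of an aldehyde; the dinuclear zinc alkynylide delivers the propiolate to one face of heptanal and sets the 4S carbinol, which becomes the butenolide stereocentre.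

Step 2
Reactants: 3 methyl (4S)-4-hydroxydec-2-ynoate
Product: 5 (5S)-5-hexyl-3-(tributylstannyl)furan-2(5H)-one, via hydroxy stannyl enoate 4 (not isolated)
Conditions: Bu3SnH, Pd(PPh3)4 (2 mol%), THF, 0 → 25 °C; then PPTS (cat.), PhMe, 60 °C
Reagents that add atoms: tributyltin hydride, CCCC[SnH](CCCC)CCCC
Why: Palladium-catalysed syn-hydrostannation of the ynoate puts tin α and hydrogen β, so ester and carbinol are cis and lactonise to the α-stannyl butenolide; the stereocentre is not touched.

Step 3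
Reactants: 5 (5S)-5-hexyl-3-(tributylstannyl)furan-2(5H)-one; 6 tert-butyl 2-bromoprop-2-enoate
Product: 7 tert-butyl 2-[(5S)-5-hexyl-2-oxo-2,5-dihydrofuran-3-yl]prop-2-enoate
Conditions: Pd2(dba)3 (2.5 mol%), AsPh3 (20 mol%), CuI (10 mol%), NMP, 25 °C; used at once
Reagents that add atoms: none
Why: Copper-assisted Stille coupling of the alkenylstannane with the α-bromoacrylate runs under neutral conditions that leave the base-labile γ-centre of the butenolide intact.

Step 4
Reactants: 8 ethyl glyoxylate; 9 (1E)-1-methoxybuta-1,3-diene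
Product: 10 ethyl (2S,6R)-6-methoxy-3,6-dihydro-2H-pyran-2-carboxylate
Conditions: (S)-BINOL–TiCl2(OiPr)2 (10 mol%; antipode chosen for 2S), CH2Cl2, −30 °C
Reagents that add atoms: none
Why: BINOL–titanium-catalysed asymmetric hetero-Diels–Alder reaction; the catalyst shields one face of the glyoxylate and sets C2 as S in the endo (cis) adduct, while the acetal centre is removed in step 6.

Step 5
Reactants: 10 ethyl (2S,6R)-6-methoxy-3,6-dihydro-2H-pyran-2-carboxylate; 11 prop-2-enyl acetate
Product: 12 prop-2-enyl 3-[(2S,6R)-6-methoxy-3,6-dihydro-2H-pyran-2-yl]-3-oxopropanoate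
Conditions: LiN(iPr)2 (2.2 equiv), 11 (2.2 equiv), THF, −78 °C; then 10; aq. NH4Cl
Reagents that add atoms: none
Why: Crossed Claisen condensation; the lithium enolate of allyl acetate acylates on the activated α-alkoxy ester at −78 °C faster than it deprotonates C2, and the product is stored as its enolate, so the 2S centre is kept.

Step 6
Reactants: 12 prop-2-enyl 3-[(2S,6R)-6-methoxy-3,6-dihydro-2H-pyran-2-yl]-3-oxopropanoate
Product: 14 prop-2-enyl 3-oxo-3-[(2S)-6-oxo-3,6-dihydro-2H-pyran-2-yl]propanoate, via lactol 13 (not isolated)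
Conditions: CrO3, H2SO4, H2O/acetone, 0 °C
Reagents that add atoms: water, O
Why: Jones oxidation; acid hydrolysis of the allylic acetal to the lactol and chromic acid oxidation give the 5,6-dihydropyran-2-one without touching the β-ketoester or the stereocentre.

Step 7
Reactants: 15 tert-butyl prop-2-enoate; 16 2,2-dimethoxyacetaldehyde
Product: 17 tert-butyl 3-hydroxy-4,4-dimethoxy-2-methylidenebutanoate (racemic)
Conditions: DABCO (0.5 equiv), 1,4-dioxane/H2O, 25 °C
Reagents that add atoms: none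
Why: Morita–Baylis–Hillman reaction of the acrylate with the reactive α,α-dialkoxy aldehyde; the carbinol centre is lost in step 8, so no control is needed.

Step 8
Reactants: 17 tert-butyl 3-hydroxy-4,4-dimethoxy-2-methylidenebutanoate
Product: 18 tert-butyl (2Z)-2-(bromomethyl)-4,4-dimethoxybut-2-enoate
Conditions: NBS, Me2S, CH2Cl2, −20 → 25 °C
Reagents that add atoms: N-bromosuccinimide, O=C1CCC(=O)N1Br
Why: The NBS–Me2S sulfonium salt activates the Baylis–Hillman alcohol and bromide enters with allylic transposition (SN2'), giving the more stable trisubstituted allylic bromide.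

Step 9
Reactants: 14 prop-2-enyl 3-oxo-3-[(2S)-6-oxo-3,6-dihydro-2H-pyran-2-yl]propanoate; 18 tert-butyl (2Z)-2-(bromomethyl)-4,4-dimethoxybut-2-enoate
Product: 19 1-tert-butyl 5-prop-2-enyl (2E)-2-(2,2-dimethoxyethylidene)-4-[(2S)-6-oxo-3,6-dihydro-2H-pyran-2-carbonyl]pentanedioate (both C4 epimers)
Conditions: K2CO3, acetone, 0 → 25 °C
Reagents that add atoms: none
Why: SN2 C-alkylation of the soft β-ketoester enolate by the allylic bromide under mild carbonate conditions; the new centre is erased later, and the pyranone centre is safe because enolisation goes towards the 1,3-dicarbonyl carbon.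

Step 10
Reactants: 19 1-tert-butyl 5-prop-2-enyl (2E)-2-(2,2-dimethoxyethylidene)-4-[(2S)-6-oxo-3,6-dihydro-2H-pyran-2-carbonyl]pentanedioate
Product: 20 prop-2-enyl 2-[(5-hydroxy-2-oxo-2,5-dihydrofuran-3-yl)methyl]-3-oxo-3-[(2S)-6-oxo-3,6-dihydro-2H-pyran-2-yl]propanoate (epimers at chain C2 and at the lactol carbon)
Conditions: CF3CO2H/H2O (9:1), CH2Cl2, 40 °C
Reagents that add atoms: water, O
Why: Acidolysis of the tert-butyl ester and hydrolysis of the acetal give the formylacrylic acid, which isomerises under acid and closes to the cyclic pseudoacid (γ-hydroxybutenolide), the form the biogenetic partner is presumed to have.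

Step 11
Reactants: 20 prop-2-enyl 2-[(5-hydroxy-2-oxo-2,5-dihydrofuran-3-yl)methyl]-3-oxo-3-[(2S)-6-oxo-3,6-dihydro-2H-pyran-2-yl]propanoate; 7 tert-butyl 2-[(5S)-5-hexyl-2-oxo-2,5-dihydrofuran-3-yl]prop-2-enoate
Product: 23 6-tert-butyl 8-prop-2-enyl (5S,6S)-6-[(5S)-5-hexyl-2-oxo-2,5-dihydrofuran-3-yl]-3-hydroxy-1-oxo-8-[(2S)-6-oxo-3,6-dihydro-2H-pyran-2-carbonyl]-2-oxaspiro[4.4]nonane-6,8-dicarboxylate (8-acyl cis to the C1 lactone carbonyl; lactol epimers), via ring-opened formylacrylate 21 (not isolated), via acyclic Michael adduct 22 (not isolated)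
Conditions: Mg[N(SiMe3)2]2 (1.05 equiv), THF, −40 °C; then 7, −40 → 0 °C; aq. HCl (pH 3)
Reagents that add atoms: none
Why: Proposed new method: the magnesium amide removes the two most acidic protons of 20, which opens the pseudoacid to the (Z)-formylacrylate carboxylate 21 and gives a magnesium-chelated β-ketoester enolate; this enolate adds to the acrylate 7 (first Michael addition) and the ester enolate born in 22 is trapped at once, 5-exo-trig, by the enal β-carbon (second Michael addition), after which acidification closes the γ-oxo acid to the spiro-lactol; the magnesium ion is expected to bridge the ester enolate oxygen, the carboxylate and the more basic ketone so that these three groups end on one ring face (cis-dicarboxyl arrangement, acyl syn), and the chelated enolate is attacked on the face away from the pyranone ring, which fixes the absolute sense of the two quaternary ring carbons; the closest known reactions are base-mediated Michael/Michael [3+2] ring closures of 1,3-dicarbonyl donor–acceptors and conjugate additions to ring-opened γ-hydroxybutenolides.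

Step 12
Reactants: 23 6-tert-butyl 8-prop-2-enyl (5S,6S)-6-[(5S)-5-hexyl-2-oxo-2,5-dihydrofuran-3-yl]-3-hydroxy-1-oxo-8-[(2S)-6-oxo-3,6-dihydro-2H-pyran-2-carbonyl]-2-oxaspiro[4.4]nonane-6,8-dicarboxylate
Product: 25 tert-butyl (5S,6S,8S)-6-[(5S)-5-hexyl-2-oxo-2,5-dihydrofuran-3-yl]-3-hydroxy-1-oxo-8-[(2S)-6-oxo-3,6-dihydro-2H-pyran-2-carbonyl]-2-oxaspiro[4.4]nonane-6-carboxylate (lactol epimers), via exocyclic enol 24 (not isolated)
Conditions: Pd(PPh3)4 (5 mol%), HCO2H, Et3N, THF, 0 °C
Reagents that add atoms: none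
Why: Tsuji-type deallylation–decarboxylation; zerovalent palladium ionises the allyl ester, CO2 is lost and formate reduces the allyl group, and the resulting enol(ate) 24 takes up hydrogen on the face opposite the pseudo-axial tert-butyl ester (the bulky butenolide sits pseudo-equatorial), so the acyl group stays cis to both carboxyl groups (8S), while the neutral buffer avoids epimerisation next to the ketone.

Step 13
Reactants: 25 tert-butyl (5S,6S,8S)-6-[(5S)-5-hexyl-2-oxo-2,5-dihydrofuran-3-yl]-3-hydroxy-1-oxo-8-[(2S)-6-oxo-3,6-dihydro-2H-pyran-2-carbonyl]-2-oxaspiro[4.4]nonane-6-carboxylate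
Product: 26 tert-butyl (5S,6S,8S)-6-[(5S)-5-hexyl-2-oxo-2,5-dihydrofuran-3-yl]-3-hydroxy-8-{(S)-hydroxy[(2S)-6-oxo-3,6-dihydro-2H-pyran-2-yl]methyl}-1-oxo-2-oxaspiro[4.4]nonane-6-carboxylate (lactol epimers)
Conditions: NaBH4, CeCl3·7H2O, MeOH, −78 °C; aq. citric acid
Reagents that add atoms: none
Why: Luche reduction; CeCl3 in methanol masks the lactol as its methyl acetal in the flask and makes borohydride 1,2-selective, so only the ketone is reduced, and hydride adds anti to the C–O bond of the α-acyloxy centre (Felkin–Anh polar model) to give the threo (S) carbinol.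

Step 14
Reactants: 26 tert-butyl (5S,6S,8S)-6-[(5S)-5-hexyl-2-oxo-2,5-dihydrofuran-3-yl]-3-hydroxy-8-{(S)-hydroxy[(2S)-6-oxo-3,6-dihydro-2H-pyran-2-yl]methyl}-1-oxo-2-oxaspiro[4.4]nonane-6-carboxylate
Product: 27 target
Conditions: CF3CO2H, CH2Cl2, 0 → 25 °C; aqueous work-up, crystallisation
Reagents that add atoms: none
Why: Acid-catalysed cleavage of the tert-butyl ester (loss of isobutene) frees the ring acid; the lactol carbon equilibrates by ring–chain tautomerism of the pseudoacid and is collected as the natural 3S epimer, the thermodynamic crystalline form.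

**Compound list**

1 | heptanal | CCCCCCC=O | starting material
2 | methyl propiolate | C#CC(=O)OC | starting material
3 | methyl (4S)-4-hydroxydec-2-ynoate | CCCCCC[C@H](O)C#CC(=O)OC | intermediate
4 | methyl (2E,4S)-4-hydroxy-2-(tributylstannyl)dec-2-enoate | CCCCCC[C@H](O)/C=C(\C(=O)OC)[Sn](CCCC)(CCCC)CCCC | intermediate
5 | (5S)-5-hexyl-3-(tributylstannyl)furan-2(5H)-one | CCCCCC[C@H]1C=C([Sn](CCCC)(CCCC)CCCC)C(=O)O1 | intermediate
6 | tert-butyl 2-bromoprop-2-enoate | C=C(Br)C(=O)OC(C)(C)C | starting material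
7 | tert-butyl 2-[(5S)-5-hexyl-2-oxo-2,5-dihydrofuran-3-yl]prop-2-enoate | CCCCCC[C@H]1C=C(C(=C)C(=O)OC(C)(C)C)C(=O)O1 | intermediate
8 | ethyl glyoxylate | CCOC(=O)C=O | starting material
9 | (1E)-1-methoxybuta-1,3-diene | CO/C=C/C=C | starting material
10 | ethyl (2S,6R)-6-methoxy-3,6-dihydro-2H-pyran-2-carboxylate | CCOC(=O)[C@@H]1CC=C[C@H](OC)O1 | intermediate
11 | prop-2-enyl acetate | CC(=O)OCC=C | starting material
12 | prop-2-enyl 3-[(2S,6R)-6-methoxy-3,6-dihydro-2H-pyran-2-yl]-3-oxopropanoate | C=CCOC(=O)CC(=O)[C@@H]1CC=C[C@H](OC)O1 | intermediate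
13 | prop-2-enyl 3-[(2S)-6-hydroxy-3,6-dihydro-2H-pyran-2-yl]-3-oxopropanoate (lactol, both anomers) | C=CCOC(=O)CC(=O)[C@@H]1CC=CC(O)O1 | intermediate
14 | prop-2-enyl 3-oxo-3-[(2S)-6-oxo-3,6-dihydro-2H-pyran-2-yl]propanoate | C=CCOC(=O)CC(=O)[C@@H]1CC=CC(=O)O1 | intermediate
15 | tert-butyl prop-2-enoate | C=CC(=O)OC(C)(C)C | starting material
16 | 2,2-dimethoxyacetaldehyde | COC(OC)C=O | starting material
17 | tert-butyl 3-hydroxy-4,4-dimethoxy-2-methylidenebutanoate (racemic) | C=C(C(O)C(OC)OC)C(=O)OC(C)(C)C | intermediate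
18 | tert-butyl (2Z)-2-(bromomethyl)-4,4-dimethoxybut-2-enoate | BrC/C(=C\C(OC)OC)C(=O)OC(C)(C)C | intermediate
19 | 1-tert-butyl 5-prop-2-enyl (2E)-2-(2,2-dimethoxyethylidene)-4-[(2S)-6-oxo-3,6-dihydro-2H-pyran-2-carbonyl]pentanedioate (both C4 epimers) | C=CCOC(=O)C(C/C(=C\C(OC)OC)C(=O)OC(C)(C)C)C(=O)[C@@H]1CC=CC(=O)O1 | intermediate
20 | prop-2-enyl 2-[(5-hydroxy-2-oxo-2,5-dihydrofuran-3-yl)methyl]-3-oxo-3-[(2S)-6-oxo-3,6-dihydro-2H-pyran-2-yl]propanoate (epimers at chain C2 and lactol carbon) | C=CCOC(=O)C(CC1=CC(O)OC1=O)C(=O)[C@@H]2CC=CC(=O)O2 | intermediate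
21 | (2Z)-2-(2-oxoethylidene)-5-oxo-5-[(2S)-6-oxo-3,6-dihydro-2H-pyran-2-yl]-4-[(prop-2-enyloxy)carbonyl]pentanoic acid (drawn as the acid; present as its magnesium salt) | C=CCOC(=O)C(C/C(=C/C=O)C(=O)O)C(=O)[C@@H]1CC=CC(=O)O1 | intermediate
22 | acyclic Michael adduct of 21 and 7 (new bond between the β-ketoester carbon and the acrylate CH2; drawn with H on the ester α-carbon, present as its magnesium enolate) | CCCCCC[C@H]1C=C(C(C(=O)OC(C)(C)C)C[C@@](C(=O)OCC=C)(C(=O)[C@@H]2CC=CC(=O)O2)C/C(=C/C=O)C(=O)O)C(=O)O1 | intermediate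
23 | 6-tert-butyl 8-prop-2-enyl (5S,6S)-6-[(5S)-5-hexyl-2-oxo-2,5-dihydrofuran-3-yl]-3-hydroxy-1-oxo-8-[(2S)-6-oxo-3,6-dihydro-2H-pyran-2-carbonyl]-2-oxaspiro[4.4]nonane-6,8-dicarboxylate (8-acyl cis to the C1 lactone carbonyl; lactol epimers) | CCCCCC[C@H]1C=C([C@]2(C(=O)OC(C)(C)C)C[C@@](C(=O)OCC=C)(C(=O)[C@@H]3CC=CC(=O)O3)C[C@]23CC(O)OC3=O)C(=O)O1 | intermediate
24 | exocyclic C8 enol of 25 (palladium-bound in the flask) | CCCCCC[C@H]1C=C([C@]2(C(=O)OC(C)(C)C)CC(=C(O)[C@@H]3CC=CC(=O)O3)C[C@]23CC(O)OC3=O)C(=O)O1 | intermediate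
25 | tert-butyl (5S,6S,8S)-6-[(5S)-5-hexyl-2-oxo-2,5-dihydrofuran-3-yl]-3-hydroxy-1-oxo-8-[(2S)-6-oxo-3,6-dihydro-2H-pyran-2-carbonyl]-2-oxaspiro[4.4]nonane-6-carboxylate (lactol epimers) | CCCCCC[C@H]1C=C([C@]2(C(=O)OC(C)(C)C)C[C@@H](C(=O)[C@@H]3CC=CC(=O)O3)C[C@]23CC(O)OC3=O)C(=O)O1 | intermediate
26 | tert-butyl (5S,6S,8S)-6-[(5S)-5-hexyl-2-oxo-2,5-dihydrofuran-3-yl]-3-hydroxy-8-{(S)-hydroxy[(2S)-6-oxo-3,6-dihydro-2H-pyran-2-yl]methyl}-1-oxo-2-oxaspiro[4.4]nonane-6-carboxylate (lactol epimers) | CCCCCC[C@H]1C=C([C@]2(C(=O)OC(C)(C)C)C[C@@H]([C@H](O)[C@@H]3CC=CC(=O)O3)C[C@]23CC(O)OC3=O)C(=O)O1 | intermediate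
27 | (3S,5S,6S,8S)-6-[(5S)-5-hexyl-2-oxo-2,5-dihydrofuran-3-yl]-3-hydroxy-8-{(S)-hydroxy[(2S)-6-oxo-3,6-dihydro-2H-pyran-2-yl]methyl}-1-oxo-2-oxaspiro[4.4]nonane-6-carboxylic acid | CCCCCC[C@H]1C=C([C@]2(C(=O)O)C[C@@H]([C@H](O)[C@@H]3CC=CC(=O)O3)C[C@]23C[C@@H](O)OC3=O)C(=O)O1 | target

**Step count and risks**

Total: 14 steps. Longest linear sequence: 9 steps (4, 5, 6, 9, 10, 11, 12, 13, 14).

Most likely to fail, first: step 11. The magnesium enolate may stop after the first conjugate addition, the transient ester enolate next to the butenolide may scramble the γ-centre, and the cis arrangement of the two carboxyl carbons rests on a chelation model. Fallback: set out from 19. Zerovalent palladium (Pd(PPh3)4) with HCO2H/Et3N removes the allyl ester and CO2 first and gives the ketone tert-butyl (2E)-4,4-dimethoxy-2-{3-oxo-3-[(2S)-6-oxo-3,6-dihydro-2H-pyran-2-yl]propyl}but-2-enoate F1. CF3CO2H/H2O turns it into the pseudoacid (6S)-6-[4-(5-hydroxy-2-oxo-2,5-dihydrofuran-3-yl)butanoyl]-5,6-dihydro-2H-pyran-2-one F2. F2 and 7 are then joined by enamine activation (pyrrolidine, PhCO2H, CHCl3): the ketone enamine adds to 7, the zwitterionic ester enolate closes on the iminium-activated formylacrylate, and hydrolysis gives 25, where the route is rejoined. The ring C–H is then set during C–C bond formation, no metal enolate is present, and step 12 is not needed.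

Second: step 12. Protonation of the enol could give the C8 epimer, since the facial preference rests on a conformational argument. Fallback: set out from 23. Luche reduction of the ketone first gives the β-hydroxy ester 6-tert-butyl 8-prop-2-enyl (5S,6S)-6-[(5S)-5-hexyl-2-oxo-2,5-dihydrofuran-3-yl]-3-hydroxy-8-{(S)-hydroxy[(2S)-6-oxo-3,6-dihydro-2H-pyran-2-yl]methyl}-1-oxo-2-oxaspiro[4.4]nonane-6,8-dicarboxylate F3. Pd(PPh3)4 with morpholine frees the corresponding 8-carboxylic acid F4. A photocatalytic hydrodecarboxylation (9-mesityl-10-methylacridinium tetrafluoroborate, PhSSPh, blue light) replaces CO2H by H through a tertiary radical, which takes its hydrogen atom from thiophenol on the face away from the pseudo-axial ester, and gives 26, where the route is rejoined. A radical hydrogen-atom transfer thus replaces the enol protonation.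

Third: step 13. Felkin control by the acyloxy-bearing centre may be modest next to the branched ring carbon. Fallback: set out from 25. CF3CO2H first removes the tert-butyl ester and gives the keto acid (5S,6S,8S)-6-[(5S)-5-hexyl-2-oxo-2,5-dihydrofuran-3-yl]-3-hydroxy-1-oxo-8-[(2S)-6-oxo-3,6-dihydro-2H-pyran-2-carbonyl]-2-oxaspiro[4.4]nonane-6-carboxylic acid F5. The free carboxyl group, cis to the acyl group, then directs the reduction: Me4NBH(OAc)3 in MeCN/AcOH exchanges an acetate for the carboxylate and delivers hydride within the molecule (Evans–Saksena-type directed reduction). The acidic medium keeps the lactol closed, and the product is 27 directly.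

Further compounds
F1 | step 11 | tert-butyl (2E)-4,4-dimethoxy-2-{3-oxo-3-[(2S)-6-oxo-3,6-dihydro-2H-pyran-2-yl]propyl}but-2-enoate | O=C(CC/C(=C\C(OC)OC)C(=O)OC(C)(C)C)[C@@H]1CC=CC(=O)O1
F2 | step 11 | (6S)-6-[4-(5-hydroxy-2-oxo-2,5-dihydrofuran-3-yl)butanoyl]-5,6-dihydro-2H-pyran-2-one (lactol epimers) | O=C(CCC1=CC(O)OC1=O)[C@@H]2CC=CC(=O)O2
F3 | step 12 | 6-tert-butyl 8-prop-2-enyl (5S,6S)-6-[(5S)-5-hexyl-2-oxo-2,5-dihydrofuran-3-yl]-3-hydroxy-8-{(S)-hydroxy[(2S)-6-oxo-3,6-dihydro-2H-pyran-2-yl]methyl}-1-oxo-2-oxaspiro[4.4]nonane-6,8-dicarboxylate | CCCCCC[C@H]1C=C([C@]2(C(=O)OC(C)(C)C)C[C@@](C(=O)OCC=C)([C@H](O)[C@@H]3CC=CC(=O)O3)C[C@]23CC(O)OC3=O)C(=O)O1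
F4 | step 12 | (5S,6S)-6-(tert-butoxycarbonyl)-6-[(5S)-5-hexyl-2-oxo-2,5-dihydrofuran-3-yl]-3-hydroxy-8-{(S)-hydroxy[(2S)-6-oxo-3,6-dihydro-2H-pyran-2-yl]methyl}-1-oxo-2-oxaspiro[4.4]nonane-8-carboxylic acid | CCCCCC[C@H]1C=C([C@]2(C(=O)OC(C)(C)C)C[C@@](C(=O)O)([C@H](O)[C@@H]3CC=CC(=O)O3)C[C@]23CC(O)OC3=O)C(=O)O1
F5 | step 13 | (5S,6S,8S)-6-[(5S)-5-hexyl-2-oxo-2,5-dihydrofuran-3-yl]-3-hydroxy-1-oxo-8-[(2S)-6-oxo-3,6-dihydro-2H-pyran-2-carbonyl]-2-oxaspiro[4.4]nonane-6-carboxylic acid | CCCCCC[C@H]1C=C([C@]2(C(=O)O)C[C@@H](C(=O)[C@@H]3CC=CC(=O)O3)C[C@]23CC(O)OC3=O)C(=O)O1
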